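**Retrosynthetic overview**

1. Target ⇐ diacetate 26 by allylic hydroxylation at C7. 26 ⇐ ring A 2α,3α-diol 21 (angelate on the equatorial O2, acetates on O3 and O20). 21 ⇐ 3-ketone 19 (α-hydroxylation at C2, then hydride to the equatorial side of C3).
2. 19 ⇐ alcohol 18 ⇐ acyclic epoxy-triene 17. One titanocene-mediated radical cascade closes ring A (C4–C5), then ring B (C9–C10), and ends as the C8=C17 methylene.
3. Enabling feature: in rings A and B the oxygenated C3, the gem-dimethyl C4, the fully substituted C10 and the methylene-bearing C8 form the head-to-tail 1,5-pattern O–C3–C4 / C5=C10 / C9=C8(C17). A radical generated at C4 from a C3–C4 epoxide is therefore relayed through C10 to C9. The unusual cis relation of H9 and C20 is stored as a Z C8=C9 alkene, and the absolute configuration as one (S)-epoxide.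
4. 17 ⇐ two Z-selective Still–Gennari olefinations (C8=C9, then C5=C10) on an aldehyde cut from (R)-linalool (C11–C16 with the C13 carbinol) and a Shi-epoxidised phosphonate (C1–C4, C10, C20).

Key step: step 12

Remark on locants: labdane numbering is used (C1–C10 decalin, C11–C16 side chain, C17 exocyclic CH2, C20 the CH2O group on C10); α is the face of H5.
Assumption: the L-fructose-derived Shi ketone (mirror image of the common D-fructose catalyst) and (R)-(−)-linalool of high enantiomeric purity are taken as available.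

**Route**

Step 1
Reactants: 1 (R)-(−)-linalool
Product: 2 triethyl{[(3R)-3,7-dimethylocta-1,6-dien-3-yl]oxy}silane
Conditions: Et3SiOTf, 2,6-lutidine, CH2Cl2, 0 °C
Reagents that add atoms: triethylsilyl trifluoromethanesulfonate, CC[Si](CC)(CC)OS(=O)(=O)C(F)(F)F
Why: Silyl ether formation with the silyl triflate should cap the hindered tertiary allylic alcohol so that O13 cannot add to the enoates made later; C13 comes from the chiral pool and is not touched.

Step 2
Reactants: 2 triethyl{[(3R)-3,7-dimethylocta-1,6-dien-3-yl]oxy}silane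
Product: 3 (4R)-4-methyl-4-[(triethylsilyl)oxy]hex-5-enal
Conditions: O3, CH2Cl2, −78 °C (Sudan Red 7B end point); then PPh3, −78 °C → rt
Reagents that add atoms: ozone, [O-][O+]=O
Why: Ozonolysis with reductive work-up should cleave only the electron-rich trisubstituted alkene, because the vinyl group is monosubstituted and sits next to the quaternary silyloxy carbon.

Step 3
Reactants: 3 (4R)-4-methyl-4-[(triethylsilyl)oxy]hex-5-enal; 4 ethyl 2-[bis(2,2,2-trifluoroethoxy)phosphoryl]propanoate
Product: 5 ethyl (2Z,6R)-2,6-dimethyl-6-[(triethylsilyl)oxy]octa-2,7-dienoate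
Conditions: KN(SiMe3)2, 18-crown-6, THF, −78 °C
Reagents that add atoms: none
Why: The Still–Gennari variant of the Horner–Wadsworth–Emmons olefination should give the Z trisubstituted enoate, which places the ester carbon (future C7) cis to the C11 chain and the methyl group (future C17) trans to it.

Step 4
Reactants: 5 ethyl (2Z,6R)-2,6-dimethyl-6-[(triethylsilyl)oxy]octa-2,7-dienoate
Product: 6 (2Z,6R)-2,6-dimethyl-6-[(triethylsilyl)oxy]octa-2,7-dien-1-ol
Conditions: i-Bu2AlH, CH2Cl2, −78 °C; Rochelle salt work-up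
Reagents that add atoms: none
Why: 1,2-Reduction of the enoate by the aluminium hydride should give the allylic alcohol with the alkene geometry unchanged.

Step 5
Reactants: 6 (2Z,6R)-2,6-dimethyl-6-[(triethylsilyl)oxy]octa-2,7-dien-1-ol
Product: 7 {[(3R,6Z)-8-bromo-3,7-dimethylocta-1,6-dien-3-yl]oxy}triethylsilane
Conditions: CBr4, PPh3, CH2Cl2, −20 → 0 °C
Reagents that add atoms: carbon tetrabromide, BrC(Br)(Br)Br
Why: The Appel reaction should replace the primary allylic hydroxyl by bromide through SN2 displacement under neutral conditions, without allylic transposition or loss of the Z geometry.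

Step 6
Reactants: 7 {[(3R,6Z)-8-bromo-3,7-dimethylocta-1,6-dien-3-yl]oxy}triethylsilane; 8 N-tert-butylethanimine
Product: 10 (4Z,8R)-4,8-dimethyl-8-[(triethylsilyl)oxy]deca-4,9-dienal, via alkylated tert-butylimine 9 (not isolated)
Conditions: 8, LiN(i-Pr)2, THF, 0 °C; 7, −78 °C → rt; then AcOH/NaOAc/H2O (pH 4.5), rt
Reagents that add atoms: water, O
Why: SN2 alkylation of the metalated imine (aza-enolate) with the primary allylic bromide followed by mild hydrolysis should add C6 and C5 as a two-carbon aldehyde unit without the self-condensation of an acetaldehyde enolate.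

Step 7
Reactants: 11 5-bromo-2-methylpent-2-ene
Product: 12 (3S)-3-(2-bromoethyl)-2,2-dimethyloxirane
Conditions: 1,2:4,5-di-O-isopropylidene-β-L-erythro-2,3-hexodiulo-2,6-pyranose (0.3 equiv), KHSO5 (Oxone), K2CO3, Bu4NHSO4, MeCN/dimethoxymethane/aqueous Na2B4O7 buffer, 0 °C
Reagents that add atoms: potassium peroxymonosulfate, [K+].[O-]S(=O)(=O)OO
Why: Shi asymmetric epoxidation transfers oxygen from the chiral dioxirane through a spiro transition state to one face of the trisubstituted alkene; the L-series ketone should give the (S)-epoxide (the D-series catalyst gives R), and no alkoxide is formed that could displace the bromide.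

Step 8
Reactants: 12 (3S)-3-(2-bromoethyl)-2,2-dimethyloxirane; 13 methyl 2-[bis(2,2,2-trifluoroethoxy)phosphoryl]acetate
Product: 14 methyl 2-[bis(2,2,2-trifluoroethoxy)phosphoryl]-4-[(2S)-3,3-dimethyloxiran-2-yl]butanoate (both epimers at C2)
Conditions: NaH, NaI (cat.), DMF, 0 → 50 °C (13 in excess)
Reagents that add atoms: none
Why: C-alkylation of the stabilised phosphonoacetate anion by the primary bromide (SN2) should leave the trisubstituted epoxide untouched; the new α-centre is lost in the next olefination.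

Step 9
Reactants: 10 (4Z,8R)-4,8-dimethyl-8-[(triethylsilyl)oxy]deca-4,9-dienal; 14 methyl 2-[bis(2,2,2-trifluoroethoxy)phosphoryl]-4-[(2S)-3,3-dimethyloxiran-2-yl]butanoate
Product: 15 methyl (2Z,6Z,10R)-2-{2-[(2S)-3,3-dimethyloxiran-2-yl]ethyl}-6,10-dimethyl-10-[(triethylsilyl)oxy]dodeca-2,6,11-trienoate
Conditions: KN(SiMe3)2, 18-crown-6, THF, −78 °C
Reagents that add atoms: none
Why: A second Still–Gennari olefination with the α-alkyl phosphonate and the unhindered aldehyde should give the Z enoate, which puts the ester carbon (C20) cis and the C1 chain trans to C6, the geometry a chair closure of ring A requires.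

Step 10
Reactants: 15 methyl (2Z,6Z,10R)-2-{2-[(2S)-3,3-dimethyloxiran-2-yl]ethyl}-6,10-dimethyl-10-[(triethylsilyl)oxy]dodeca-2,6,11-trienoate
Product: 16 (2Z,6Z,10R)-2-{2-[(2S)-3,3-dimethyloxiran-2-yl]ethyl}-6,10-dimethyl-10-[(triethylsilyl)oxy]dodeca-2,6,11-trien-1-ol
Conditions: i-Bu2AlH, CH2Cl2, −78 °C; Rochelle salt work-up
Reagents that add atoms: none
Why: The enoate should be reduced to the allylic alcohol much faster than the hindered trisubstituted epoxide is opened at −78 °C.

Step 11
Reactants: 16 (2Z,6Z,10R)-2-{2-[(2S)-3,3-dimethyloxiran-2-yl]ethyl}-6,10-dimethyl-10-[(triethylsilyl)oxy]dodeca-2,6,11-trien-1-ol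
Product: 17 tert-butyldimethylsilyl ether of 16 (epoxy-triene with C20–OSiMe2t-Bu and C13–OSiEt3)
Conditions: t-BuMe2SiCl, imidazole, DMF, 0 °C → rt
Reagents that add atoms: tert-butyldimethylsilyl chloride, CC(C)(C)[Si](C)(C)Cl
Why: Silylation of the primary allylic alcohol gives a C20 protecting group that is inert to trivalent titanium, to enolate formation and to bulky hydride, and that leaves together with the C13 silyl ether later.

Step 12
Reactants: 17 tert-butyldimethylsilyl ether of 16
Product: 18 (13R)-20-[(tert-butyldimethylsilyl)oxy]-13-[(triethylsilyl)oxy]-9βH-labda-8(17),14-dien-3β-ol (5α-H; 10β-CH2O; side chain on C9 α)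
Conditions: Cp2TiCl2 (2.5 equiv), Mn dust, THF, rt, slow addition of 17 at high dilution; then aqueous NaH2PO4, air
Reagents that add atoms: none
Why: Cp2TiCl (trivalent titanium, formed in the flask from Cp2TiCl2 and Mn) opens the epoxide by single-electron transfer at the C4–O bond; the tertiary C4 radical adds 6-endo-trig to C5 (ring A), the resulting tertiary C10 radical adds 6-endo-trig to C9 of the Z alkene (ring B, the C9–C10 bond), and the tertiary C8 radical is captured by a second Cp2TiCl and loses a C17 hydrogen (β-hydride elimination or mixed disproportionation) to leave the C8=C17 methylene. The closest known reaction type is the titanocene-mediated radical polycyclization of epoxypolyprenes to 3β-hydroxy terpenoids with exocyclic methylene groups. C3 keeps the S configuration of the epoxide, and C5 follows from a chair transition state with the C3 titanoxy group equatorial and with C6, which is trans to C1 on the alkene, equatorial (H5 α). C10 follows from trans closure of ring B on the face of the planar C10 radical syn to H5 (CH2O axial, β), and C9 follows from the Z geometry, which places C11 axial (α) in the chair of ring B, so that H9 is cis to C20. The step needs 6-endo rather than 5-exo attack, secured at both alkenes because the attacked carbon is the less substituted one and the radical formed is tertiary, and it needs hydrogen loss at C17 before the hindered C8 radical is reduced or reaches the vinyl group, which slow addition at high dilution should favour; both silyl ethers are inert to trivalent titanium.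

Step 13
Reactants: 18 (13R)-20-[(tert-butyldimethylsilyl)oxy]-13-[(triethylsilyl)oxy]-9βH-labda-8(17),14-dien-3β-ol
Product: 19 (13R)-20-[(tert-butyldimethylsilyl)oxy]-13-[(triethylsilyl)oxy]-9βH-labda-8(17),14-dien-3-one
Conditions: Dess–Martin periodinane, pyridine, CH2Cl2, 0 °C → rt
Reagents that add atoms: none
Why: Dess–Martin oxidation of the only free (secondary) alcohol should give the ketone without affecting the alkenes or silyl ethers; C3 has by now served to relay the absolute configuration to C5, C9 and C10.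

Step 14
Reactants: 19 (13R)-20-[(tert-butyldimethylsilyl)oxy]-13-[(triethylsilyl)oxy]-9βH-labda-8(17),14-dien-3-one
Product: 20 (13R)-20-[(tert-butyldimethylsilyl)oxy]-2α-hydroxy-13-[(triethylsilyl)oxy]-9βH-labda-8(17),14-dien-3-one
Conditions: KN(SiMe3)2, THF, −78 °C; 2-(phenylsulfonyl)-3-phenyloxaziridine, −78 °C; AcOH quench
Reagents that add atoms: 2-(phenylsulfonyl)-3-phenyloxaziridine, O=S(=O)(c1ccccc1)N1OC1c1ccccc1
Why: Davis enolate hydroxylation can occur only at C2 (C4 is quaternary), and the oxaziridine should approach the α face because the β face of C2 is screened by the axial 4β-methyl and the axial C10 CH2O group, giving the equatorial 2α-alcohol.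

Step 15
Reactants: 20 (13R)-20-[(tert-butyldimethylsilyl)oxy]-2α-hydroxy-13-[(triethylsilyl)oxy]-9βH-labda-8(17),14-dien-3-one
Product: 21 (13R)-20-[(tert-butyldimethylsilyl)oxy]-13-[(triethylsilyl)oxy]-9βH-labda-8(17),14-diene-2α,3α-diol
Conditions: LiBH(s-Bu)3 (3 equiv), THF, −78 °C; then aqueous NaOH, H2O2, 0 °C
Reagents that add atoms: none
Why: The bulky trialkylborohydride should attack the C3 carbonyl along the equatorial trajectory, as it does with 2-oxygenated and with 4,4-dimethyl-3-oxo cyclohexanones, and so give the axial 3α-alcohol cis to O2; the low temperature should suppress α-ketol rearrangement.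

Step 16
Reactants: 21 (13R)-20-[(tert-butyldimethylsilyl)oxy]-13-[(triethylsilyl)oxy]-9βH-labda-8(17),14-diene-2α,3α-diol; 22 angelic acid [(Z)-2-methylbut-2-enoic acid]
Product: 24 (13R)-20-[(tert-butyldimethylsilyl)oxy]-3α-hydroxy-13-[(triethylsilyl)oxy]-9βH-labda-8(17),14-dien-2α-yl (Z)-2-methylbut-2-enoate, via angelic 2,4,6-trichlorobenzoic anhydride 23 (not isolated)
Conditions: 22, 2,4,6-trichlorobenzoyl chloride, Et3N, toluene, rt; then 21, toluene, 70 °C
Reagents that add atoms: none
Why: Yamaguchi esterification through the mixed anhydride, run without a nucleophilic amine catalyst, is the standard way to transfer the angeloyl group without Z to E isomerisation; the equatorial 2α-hydroxyl should react far faster than the axial neopentyl 3α-hydroxyl.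

Step 17
Reactants: 24 2α-angelate with C20 and C13 silyl ethers
Product: 25 (13R)-3α,13,20-trihydroxy-9βH-labda-8(17),14-dien-2α-yl (Z)-2-methylbut-2-enoate
Conditions: HF·pyridine, pyridine, THF, 0 °C → rt
Reagents that add atoms: none
Why: Buffered fluoride-mediated desilylation should remove both silyl ethers under conditions too mild to ionise the tertiary allylic alcohol or to move or isomerise the angelate.

Step 18
Reactants: 25 (13R)-3α,13,20-trihydroxy-9βH-labda-8(17),14-dien-2α-yl (Z)-2-methylbut-2-enoate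
Product: 26 (13R)-3α,20-diacetoxy-13-hydroxy-9βH-labda-8(17),14-dien-2α-yl (Z)-2-methylbut-2-enoate
Conditions: Ac2O, pyridine, 4-(dimethylamino)pyridine (cat.), CH2Cl2, rt
Reagents that add atoms: acetic anhydride, CC(=O)OC(C)=O
Why: Acetylation should take the primary C20 and the secondary C3 hydroxyls and leave the tertiary C13 alcohol, which needs forcing conditions; the angelate stays on the less hindered equatorial O2.

Step 19
Reactants: 26 (13R)-3α,20-diacetoxy-13-hydroxy-9βH-labda-8(17),14-dien-2α-yl (Z)-2-methylbut-2-enoate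
Product: 27 (13R)-3α,20-diacetoxy-7α,13-dihydroxy-9βH-labda-8(17),14-dien-2α-yl (Z)-2-methylbut-2-enoate (target, CNP0147212.1)
Conditions: SeO2 (0.5 equiv), t-BuOOH, CH2Cl2, 0 °C → rt
Reagents that add atoms: selenium dioxide, O=[Se]=O (carrier of the oxygen); tert-butyl hydroperoxide, CC(C)(C)OO (terminal oxygen source)
Why: SeO2 allylic oxidation (ene reaction at C17, then 2,3-sigmatropic shift) should hydroxylate the allylic CH2 (C7) in preference to the tertiary C9–H and return the C8=C17 alkene, with the oxygen delivered along the axial (α) direction as in 8(17)-labdenes; the vinyl group has no allylic hydrogen and the electron-poor angelate should not react.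

**Compound list**

1 | (R)-(−)-linalool | C=C[C@](C)(O)CCC=C(C)C | starting material
2 | triethyl{[(3R)-3,7-dimethylocta-1,6-dien-3-yl]oxy}silane | C=C[C@](C)(O[Si](CC)(CC)CC)CCC=C(C)C | intermediate
3 | (4R)-4-methyl-4-[(triethylsilyl)oxy]hex-5-enal | O=CCC[C@@](C)(O[Si](CC)(CC)CC)C=C | intermediate
4 | ethyl 2-[bis(2,2,2-trifluoroethoxy)phosphoryl]propanoate | CCOC(=O)C(C)P(=O)(OCC(F)(F)F)OCC(F)(F)F | starting material
5 | ethyl (2Z,6R)-2,6-dimethyl-6-[(triethylsilyl)oxy]octa-2,7-dienoate | CCOC(=O)/C(C)=C\CC[C@@](C)(O[Si](CC)(CC)CC)C=C | intermediate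
6 | (2Z,6R)-2,6-dimethyl-6-[(triethylsilyl)oxy]octa-2,7-dien-1-ol | OC/C(C)=C\CC[C@@](C)(O[Si](CC)(CC)CC)C=C | intermediate
7 | {[(3R,6Z)-8-bromo-3,7-dimethylocta-1,6-dien-3-yl]oxy}triethylsilane | BrC/C(C)=C\CC[C@@](C)(O[Si](CC)(CC)CC)C=C | intermediate
8 | N-tert-butylethanimine | CC=NC(C)(C)C | starting material
9 | N-tert-butyl imine of aldehyde 10 | CC(C)(C)N=CCC/C(C)=C\CC[C@@](C)(O[Si](CC)(CC)CC)C=C | intermediate
10 | (4Z,8R)-4,8-dimethyl-8-[(triethylsilyl)oxy]deca-4,9-dienal | O=CCC/C(C)=C\CC[C@@](C)(O[Si](CC)(CC)CC)C=C | intermediate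
11 | 5-bromo-2-methylpent-2-ene | CC(C)=CCCBr | starting material
12 | (3S)-3-(2-bromoethyl)-2,2-dimethyloxirane | CC1(C)O[C@H]1CCBr | intermediate
13 | methyl 2-[bis(2,2,2-trifluoroethoxy)phosphoryl]acetate | COC(=O)CP(=O)(OCC(F)(F)F)OCC(F)(F)F | starting material
14 | methyl 2-[bis(2,2,2-trifluoroethoxy)phosphoryl]-4-[(2S)-3,3-dimethyloxiran-2-yl]butanoate (both C2 epimers) | COC(=O)C(CC[C@@H]1OC1(C)C)P(=O)(OCC(F)(F)F)OCC(F)(F)F | intermediate
15 | methyl (2Z,6Z,10R)-2-{2-[(2S)-3,3-dimethyloxiran-2-yl]ethyl}-6,10-dimethyl-10-[(triethylsilyl)oxy]dodeca-2,6,11-trienoate | COC(=O)/C(CC[C@@H]1OC1(C)C)=C\CC/C(C)=C\CC[C@@](C)(O[Si](CC)(CC)CC)C=C | intermediate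
16 | (2Z,6Z,10R)-2-{2-[(2S)-3,3-dimethyloxiran-2-yl]ethyl}-6,10-dimethyl-10-[(triethylsilyl)oxy]dodeca-2,6,11-trien-1-ol | OC/C(CC[C@@H]1OC1(C)C)=C\CC/C(C)=C\CC[C@@](C)(O[Si](CC)(CC)CC)C=C | intermediate
17 | tert-butyldimethylsilyl ether of 16 | CC(C)(C)[Si](C)(C)OC/C(CC[C@@H]1OC1(C)C)=C\CC/C(C)=C\CC[C@@](C)(O[Si](CC)(CC)CC)C=C | intermediate
18 | (13R)-20-[(tert-butyldimethylsilyl)oxy]-13-[(triethylsilyl)oxy]-9βH-labda-8(17),14-dien-3β-ol | C=C[C@](C)(O[Si](CC)(CC)CC)CC[C@@H]1C(=C)CC[C@H]2C(C)(C)[C@@H](O)CC[C@]12CO[Si](C)(C)C(C)(C)C | intermediate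
19 | (13R)-20-[(tert-butyldimethylsilyl)oxy]-13-[(triethylsilyl)oxy]-9βH-labda-8(17),14-dien-3-one | C=C[C@](C)(O[Si](CC)(CC)CC)CC[C@@H]1C(=C)CC[C@H]2C(C)(C)C(=O)CC[C@]12CO[Si](C)(C)C(C)(C)C | intermediate
20 | (13R)-20-[(tert-butyldimethylsilyl)oxy]-2α-hydroxy-13-[(triethylsilyl)oxy]-9βH-labda-8(17),14-dien-3-one | C=C[C@](C)(O[Si](CC)(CC)CC)CC[C@@H]1C(=C)CC[C@H]2C(C)(C)C(=O)[C@H](O)C[C@]12CO[Si](C)(C)C(C)(C)C | intermediate
21 | (13R)-20-[(tert-butyldimethylsilyl)oxy]-13-[(triethylsilyl)oxy]-9βH-labda-8(17),14-diene-2α,3α-diol | C=C[C@](C)(O[Si](CC)(CC)CC)CC[C@@H]1C(=C)CC[C@H]2C(C)(C)[C@H](O)[C@H](O)C[C@]12CO[Si](C)(C)C(C)(C)C | intermediate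
22 | angelic acid [(Z)-2-methylbut-2-enoic acid] | C/C=C(/C)C(=O)O | starting material
23 | angelic 2,4,6-trichlorobenzoic anhydride | C/C=C(/C)C(=O)OC(=O)c1c(Cl)cc(Cl)cc1Cl | intermediate
24 | (13R)-20-[(tert-butyldimethylsilyl)oxy]-3α-hydroxy-13-[(triethylsilyl)oxy]-9βH-labda-8(17),14-dien-2α-yl (Z)-2-methylbut-2-enoate | C=C[C@](C)(O[Si](CC)(CC)CC)CC[C@@H]1C(=C)CC[C@H]2C(C)(C)[C@H](O)[C@H](OC(=O)/C(C)=C\C)C[C@]12CO[Si](C)(C)C(C)(C)C | intermediate
25 | (13R)-3α,13,20-trihydroxy-9βH-labda-8(17),14-dien-2α-yl (Z)-2-methylbut-2-enoate | C=C[C@](C)(O)CC[C@@H]1C(=C)CC[C@H]2C(C)(C)[C@H](O)[C@H](OC(=O)/C(C)=C\C)C[C@]12CO | intermediate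
26 | (13R)-3α,20-diacetoxy-13-hydroxy-9βH-labda-8(17),14-dien-2α-yl (Z)-2-methylbut-2-enoate | C=C[C@](C)(O)CC[C@@H]1C(=C)CC[C@H]2C(C)(C)[C@H](OC(C)=O)[C@H](OC(=O)/C(C)=C\C)C[C@]12COC(C)=O | intermediate
27 | (13R)-3α,20-diacetoxy-7α,13-dihydroxy-9βH-labda-8(17),14-dien-2α-yl (Z)-2-methylbut-2-enoate (CNP0147212.1) | C=C[C@](C)(O)CC[C@@H]1C(=C)[C@H](O)C[C@H]2C(C)(C)[C@H](OC(C)=O)[C@H](OC(=O)/C(C)=C\C)C[C@]12COC(C)=O | target

**Step count and risks**

Total steps: 19. Longest linear sequence: 17 (steps 1–6 and 9–19; steps 7 and 8 make the phosphonate fragment).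

Step 12. What may go wrong: the C10 radical is reduced or quenched before it reaches C9 (ring A only); the ring B closure passes partly through a boat and erodes the C9 configuration; hydrogen loss gives endocyclic alkene isomers; or the C8 radical adds to the vinyl group. The fallback replaces the radical cascade by a Lewis-acid-promoted cationic epoxy-polyene cyclization that ends on an allylsilane. It sets out from 3 and 13 and comes back at 18. Compound 13 is alkylated with (iodomethyl)trimethylsilane (NaH, DMF) to the silylmethyl phosphonate F1. Still–Gennari olefination of 3 with F1 gives the silylmethyl enoate F2, with the ester cis to the C11 chain so that Me3SiCH2 is C17. The operations of steps 4 to 6 and 9 to 11 then give in turn the allylic alcohol F3, the allylic bromide F4, the imine F5, the aldehyde F6, the epoxy dienoate F7 (with 14), the epoxy dienol F8 and the epoxy allylsilane F9. MeAlCl2 (CH2Cl2, −90 °C) should open the epoxide of F9 and trigger a chair–chair closure in which C5 attacks C4 and the allylsilane carbon C9 attacks C10. Loss of Me3Si can only give the C8=C17 alkene, no radical arises at C8, and the antiperiplanar addition across the Z alkene fixes C9, so that work-up returns 18.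

Step 19. What may go wrong: oxygen is delivered to the β face of C7 because the axial C9 chain crowds the α face; the C9–H is attacked instead; or the allylic alcohol is over-oxidised. The fallback sets C7 by carbonyl reduction instead of by oxygen transfer. It sets out from 26 and comes back at 27. Exhaustive allylic oxidation of 26 (SeO2, t-BuOOH, then MnO2 on the crude allylic alcohols) gives the 7-oxo enone F10, in which both C7 epimers converge. Luche reduction (NaBH4, CeCl3·7H2O, MeOH, −78 °C) should deliver hydride from the β face, because the axial α trajectory is blocked by the syn-axial C9 chain, and so give the 7α-alcohol 27 without touching the esters.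

Step 16. What may go wrong: the activated angeloyl group isomerises to the tigloyl (E) group before it is transferred, or acylation also reaches O3. The fallback builds the Z alkene on the substrate instead of transferring it. It sets out from 21 and comes back at 24. The 2α-hydroxyl of 21 is esterified with 2-[bis(2,2,2-trifluoroethoxy)phosphoryl]propanoic acid (carbodiimide coupling; no alkene geometry is at stake) to the phosphonopropanoate F11. Deprotonation (KN(SiMe3)2, 18-crown-6, THF, −78 °C, one extra equivalent for the 3-hydroxyl) and acetaldehyde should then give, by Still–Gennari olefination, the Z 2-methylbut-2-enoate 24.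

**Further compounds**

F1 | step 12 | methyl 2-[bis(2,2,2-trifluoroethoxy)phosphoryl]-3-(trimethylsilyl)propanoate | COC(=O)C(C[Si](C)(C)C)P(=O)(OCC(F)(F)F)OCC(F)(F)F
F2 | step 12 | methyl (6R)-6-methyl-6-[(triethylsilyl)oxy]-2-[(trimethylsilyl)methyl]octa-2,7-dienoate, ester cis to C4 | COC(=O)/C(C[Si](C)(C)C)=C\CC[C@@](C)(O[Si](CC)(CC)CC)C=C
F3 | step 12 | (6R)-6-methyl-6-[(triethylsilyl)oxy]-2-[(trimethylsilyl)methyl]octa-2,7-dien-1-ol, CH2OH cis to C4 | OC/C(C[Si](C)(C)C)=C\CC[C@@](C)(O[Si](CC)(CC)CC)C=C
F4 | step 12 | allylic bromide from F3 (CH2Br cis to the chain) | BrC/C(C[Si](C)(C)C)=C\CC[C@@](C)(O[Si](CC)(CC)CC)C=C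
F5 | step 12 | N-tert-butyl imine of aldehyde F6 | CC(C)(C)N=CCC/C(C[Si](C)(C)C)=C\CC[C@@](C)(O[Si](CC)(CC)CC)C=C
F6 | step 12 | (8R)-8-methyl-8-[(triethylsilyl)oxy]-4-[(trimethylsilyl)methyl]deca-4,9-dienal, C3 cis to C6 | O=CCC/C(C[Si](C)(C)C)=C\CC[C@@](C)(O[Si](CC)(CC)CC)C=C
F7 | step 12 | analogue of 15 with Me3SiCH2 in place of the C17 methyl | COC(=O)/C(CC[C@@H]1OC1(C)C)=C\CC/C(C[Si](C)(C)C)=C\CC[C@@](C)(O[Si](CC)(CC)CC)C=C
F8 | step 12 | analogue of 16 with Me3SiCH2 in place of the C17 methyl | OC/C(CC[C@@H]1OC1(C)C)=C\CC/C(C[Si](C)(C)C)=C\CC[C@@](C)(O[Si](CC)(CC)CC)C=C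
F9 | step 12 | analogue of 17 with Me3SiCH2 in place of the C17 methyl (epoxy allylsilane) | CC(C)(C)[Si](C)(C)OC/C(CC[C@@H]1OC1(C)C)=C\CC/C(C[Si](C)(C)C)=C\CC[C@@](C)(O[Si](CC)(CC)CC)C=C
F10 | step 19 | (13R)-3α,20-diacetoxy-13-hydroxy-7-oxo-9βH-labda-8(17),14-dien-2α-yl (Z)-2-methylbut-2-enoate | C=C[C@](C)(O)CC[C@@H]1C(=C)C(=O)C[C@H]2C(C)(C)[C@H](OC(C)=O)[C@H](OC(=O)/C(C)=C\C)C[C@]12COC(C)=O
F11 | step 16 | (13R)-20-[(tert-butyldimethylsilyl)oxy]-3α-hydroxy-13-[(triethylsilyl)oxy]-9βH-labda-8(17),14-dien-2α-yl 2-[bis(2,2,2-trifluoroethoxy)phosphoryl]propanoate | C=C[C@](C)(O[Si](CC)(CC)CC)CC[C@@H]1C(=C)CC[C@H]2C(C)(C)[C@H](O)[C@H](OC(=O)C(C)P(=O)(OCC(F)(F)F)OCC(F)(F)F)C[C@]12CO[Si](C)(C)C(C)(C)C
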